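## Retrosynthetic overview
1. The target is epigallocatechin-3-O-gallate-(4β→8)-epigallocatechin. The upper unit is 2R,3R,4R (2,3-cis, 3,4-trans) and the lower unit is 2R,3R, giving five stereocentres and seven rings.
2. The only skeletal cut is upper C4–lower C8. It is taken as a net C–H/C–H union of two free tea catechins that copies plant chain extension: the extension unit is the EGCG C4 cation (ring-A quinone methide) and the starter unit is EGC.
3. The cation is stored as a 4β-methyl ether, made by hydride abstraction from C4–H of EGCG under throw-away Me3Si masking. Unmasking, ionisation and C–C bond formation then occur in one flask in dilute aqueous acid with unprotected EGC.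
4. EGC is itself cut back to EGCG by enzymatic degalloylation, so one bulk compound feeds both halves.
5. Ring order: no ring is closed in the flask. Rings A, C, B and the galloyl ring (upper) and rings D, F, E (lower) arrive finished in EGCG, just as the plant joins finished flavan-3-ol units. The last event is the C4–C8 bond, which sets the fifth stereocentre.

Assumption: green-tea (−)-EGCG (≥95 %) counts as the cheap commercial starting material; it supplies all seven rings and four of the five stereocentres.

## Route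

Step 1
Reactants: 1 (−)-epigallocatechin-3-O-gallate (EGCG)
Product: 2 (−)-epigallocatechin (EGC)
Conditions: tannase (Aspergillus oryzae), citrate buffer pH 5.5, Ar, 37 °C, 3 h; EtOAc extraction at pH 5.5–6
Reagents that add atoms: none
Why: Tannase-catalysed ester hydrolysis (enzymatic acyl–oxygen cleavage of the galloyl ester) runs at pH 5.5, where neither C2 epimerisation nor pyrogallol autoxidation competes, so the 2R,3R centres are carried over untouched and the nucleophile needed in excess comes from the same bulk catechin.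

Step 2
Reactants: 1 (−)-epigallocatechin-3-O-gallate (EGCG)
Product: 4 octa-O-trimethylsilyl-4β-methoxy-EGCG, via octa-O-trimethylsilyl-EGCG 3 (not isolated)
Conditions: BSA (10 equiv), MeCN, 40 °C, 1 h, evaporate (high vacuum); then MeOSiMe3 (10 equiv), DDQ (1.1 equiv), CH2Cl2, 0 °C to rt, 2 h; pentane, filter, evaporate, use crude at once
Reagents that add atoms: N,O-bis(trimethylsilyl)acetamide (BSA), CC(=N[Si](C)(C)C)O[Si](C)(C)C; methoxytrimethylsilane, CO[Si](C)(C)C
Why: Proposed new method: after routine exhaustive BSA silylation of the eight phenols, DDQ abstracts hydride from C4–H (the only C–H bond whose cation is stabilised by the three oxygen donors of ring A), and the ion pair is trapped by MeOSiMe3 on the β face anti to the axial 3-O-acyl group (giving 4S, a centre that is erased again in step 3) while Me3Si passes to the DDQH anion, so the medium stays aprotic and the excess MeOSiMe3 keeps the oxidation-sensitive pyrogallol oxygens silylated; the closest known reaction type is the DDQ benzylic C4–H alkoxylation of per-O-benzyl or per-O-methyl flavan-3-ols in the presence of an alcohol.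

Step 3
Reactants: 4 octa-O-trimethylsilyl-4β-methoxy-EGCG; 2 (−)-epigallocatechin (EGC)
Product: 7 epigallocatechin-3-O-gallate-(4β→8)-epigallocatechin (target), via 4β-methoxy-EGCG 5 (not isolated), via EGCG ring-A para-quinone methide 6 (not isolated)
Conditions: 2 (4 equiv), slow addition of 4 in THF, degassed THF/0.1 M aq HCl (1:1), Ar, 0 °C to rt, 3 h; EtOAc extraction; Sephadex LH-20, then reversed-phase HPLC (excess 2 recovered, minor 4β→6 isomer removed)
Reagents that add atoms: none
Why: Biomimetic proanthocyanidin chain extension (leucoanthocyanidin-type SN1 Friedel–Crafts condensation through a flavan-4-yl cation/quinone methide, known for unprotected flavan-3,4-diols and flavan-3-ols in dilute acid): the aryl Me3Si ethers hydrolyse within minutes, the freed 5- and 7-OH groups expel methanol, and C8 of free EGC, the most nucleophilic and less hindered ring-D carbon, adds to the β face opposite the axial 3-O-galloyl group (which can also cover the α face as an acyloxonium ion), so C4 is set 4R (3,4-trans) under substrate control while the four existing centres are not touched and the excess of 2 suppresses oligomers.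

## Compound list
1 | (−)-epigallocatechin-3-O-gallate, EGCG, (2R,3R) | O=C(O[C@@H]1Cc2c(O)cc(O)cc2O[C@@H]1c1cc(O)c(O)c(O)c1)c1cc(O)c(O)c(O)c1 | starting material
2 | (−)-epigallocatechin, EGC, (2R,3R) | O[C@@H]1Cc2c(O)cc(O)cc2O[C@@H]1c1cc(O)c(O)c(O)c1 | intermediate
3 | 5,7,3',4',5',3'',4'',5''-octa-O-trimethylsilyl-EGCG, (2R,3R) | O=C(O[C@@H]1Cc2c(O[Si](C)(C)C)cc(O[Si](C)(C)C)cc2O[C@@H]1c1cc(O[Si](C)(C)C)c(O[Si](C)(C)C)c(O[Si](C)(C)C)c1)c1cc(O[Si](C)(C)C)c(O[Si](C)(C)C)c(O[Si](C)(C)C)c1 | intermediate
4 | octa-O-trimethylsilyl-4β-methoxy-EGCG, (2R,3R,4S), 2,3-cis-3,4-trans | O=C(O[C@@H]1[C@@H](OC)c2c(O[Si](C)(C)C)cc(O[Si](C)(C)C)cc2O[C@@H]1c1cc(O[Si](C)(C)C)c(O[Si](C)(C)C)c(O[Si](C)(C)C)c1)c1cc(O[Si](C)(C)C)c(O[Si](C)(C)C)c(O[Si](C)(C)C)c1 | intermediate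
5 | 4β-methoxy-EGCG (all phenols free), (2R,3R,4S) | O=C(O[C@@H]1[C@@H](OC)c2c(O)cc(O)cc2O[C@@H]1c1cc(O)c(O)c(O)c1)c1cc(O)c(O)c(O)c1 | intermediate
6 | EGCG ring-A para-quinone methide (C4=C4a, C7=O; neutral form of the C4 carbocation), (2R,3R) | O=C(O[C@@H]1C=C2C(O)=CC(=O)C=C2O[C@@H]1c1cc(O)c(O)c(O)c1)c1cc(O)c(O)c(O)c1 | intermediate
7 | epigallocatechin-3-O-gallate-(4β→8)-epigallocatechin, upper unit (2R,3R,4R), lower unit (2R,3R) | O=C(O[C@@H]1[C@@H](c2c(O)cc(O)c3c2O[C@H](c2cc(O)c(O)c(O)c2)[C@H](O)C3)c2c(O)cc(O)cc2O[C@@H]1c1cc(O)c(O)c(O)c1)c1cc(O)c(O)c(O)c1 | target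

## Step count and risks
Total steps: 3. Longest linear sequence: 2 (1 → 4 → 7, or 1 → 2 → 7).

**Most at risk: step 2.**
- The DDQ oxidation has never been run on aryl Me3Si ethers.
- One leaking pyrogallol silyl ether would be oxidised to a quinone.
- Silyl ethers donate less than benzyl ethers, so hydride abstraction may be slow.
- Over-oxidation at C4 is possible.

The fallback gives up transient masking and aqueous coupling in favour of permanent benzyl ethers. It sets out from 1 (upper half) and 2 (lower half) and comes back at 7. Compound 1 with BnBr and K2CO3 in DMF gives octa-O-benzyl-EGCG F1. DDQ and 2-ethoxyethanol in CH2Cl2 convert this into octa-O-benzyl-4β-(2-ethoxyethoxy)-EGCG F2. Compound 2 is benzylated in the same way to 5,7,3',4',5'-penta-O-benzyl-EGC F3. Catalytic Me3SiOTf in CH2Cl2 at −78 °C with excess F3 joins the halves to the trideca-O-benzyl 4β→8 dimer F4. Hydrogenolysis (H2, Pd(OH)2/C, THF/MeOH/H2O) then gives 7.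

**Second: step 3.**
- The 3-O-acyl group slows ionisation.
- The free electrophile can condense with itself or with the product.
- The C6 isomer may be larger than hoped.

The fallback replaces acid-driven SN1 release by a storable thioether and base-triggered quinone methide release. It sets out from 4 and comes back at 6. Compound 4 with L-cysteine hydrochloride in MeOH/0.1 M aq HCl at 40 °C is unmasked and thiolated from the β face. This gives isolable 4β-(S-L-cysteinyl)-EGCG F5, the conjugate in which plants are thought to store the extension unit. The treatment also cleaves any oligomer back to the same compound. F5 and 2 (3 equiv) are then held in degassed phosphate buffer at pH 7.5 under Ar at 30 °C. The ring-A phenolate expels the thiolate (E1cB-type) to re-form 6, which 2 captures at C8 to give 7.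

**Third: step 1.**
- Gallic acid inhibits the enzyme.
- EGC autoxidises.
- EGC is lost on extraction from water.

The fallback replaces enzymatic hydrolysis by reductive ester cleavage on the masked substrate. It sets out from 3 (made as in step 2) and comes back at 2. Compound 3 with diisobutylaluminium hydride, (Me2CHCH2)2AlH (3 equiv), in CH2Cl2 from −78 to 0 °C gives 5,7,3',4',5'-penta-O-trimethylsilyl-EGC F6 beside the silylated benzylic alcohol. Brief treatment with THF/aqueous citric acid at 0 °C strips the silyl groups, and Sephadex LH-20 chromatography delivers 2.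

Further compounds
F1 | step 2 | octa-O-benzyl-EGCG | O=C(O[C@@H]1Cc2c(OCc3ccccc3)cc(OCc3ccccc3)cc2O[C@@H]1c1cc(OCc2ccccc2)c(OCc2ccccc2)c(OCc2ccccc2)c1)c1cc(OCc2ccccc2)c(OCc2ccccc2)c(OCc2ccccc2)c1
F2 | step 2 | octa-O-benzyl-4β-(2-ethoxyethoxy)-EGCG | O=C(O[C@@H]1[C@@H](OCCOCC)c2c(OCc3ccccc3)cc(OCc3ccccc3)cc2O[C@@H]1c1cc(OCc2ccccc2)c(OCc2ccccc2)c(OCc2ccccc2)c1)c1cc(OCc2ccccc2)c(OCc2ccccc2)c(OCc2ccccc2)c1
F3 | step 2 | 5,7,3',4',5'-penta-O-benzyl-EGC | O[C@@H]1Cc2c(OCc3ccccc3)cc(OCc3ccccc3)cc2O[C@@H]1c1cc(OCc2ccccc2)c(OCc2ccccc2)c(OCc2ccccc2)c1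
F4 | step 2 | trideca-O-benzyl epigallocatechin-3-O-gallate-(4β→8)-epigallocatechin (lower 3-OH free) | O=C(O[C@@H]1[C@@H](c2c(OCc4ccccc4)cc(OCc4ccccc4)c3c2O[C@H](c2cc(OCc4ccccc4)c(OCc4ccccc4)c(OCc4ccccc4)c2)[C@H](O)C3)c2c(OCc4ccccc4)cc(OCc4ccccc4)cc2O[C@@H]1c1cc(OCc4ccccc4)c(OCc4ccccc4)c(OCc4ccccc4)c1)c1cc(OCc4ccccc4)c(OCc4ccccc4)c(OCc4ccccc4)c1
F5 | step 3 | 4β-(S-L-cysteinyl)-EGCG | O=C(O[C@@H]1[C@@H](SC[C@H](N)C(=O)O)c2c(O)cc(O)cc2O[C@@H]1c1cc(O)c(O)c(O)c1)c1cc(O)c(O)c(O)c1
F6 | step 1 | 5,7,3',4',5'-penta-O-trimethylsilyl-EGC | O[C@@H]1Cc2c(O[Si](C)(C)C)cc(O[Si](C)(C)C)cc2O[C@@H]1c1cc(O[Si](C)(C)C)c(O[Si](C)(C)C)c(O[Si](C)(C)C)c1
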